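**Retrosynthetic overview**

1. Target ⇐ Steglich acylation at O8 with (3R)-3-methyl-4-(octadecanoyloxy)butanoic acid and a late Mannich α-methylenation of an 8-hydroxy-9-silyloxy germacranolide. Germacrane numbering: lactone O–C6, ring fusion C7, C8–O-acyl, C9–OH, C10(Me)=C1, C4(Me)=C5, lactone carbons C11 and C12, exocyclic C13.
2. Ten-membered ring ⇐ C8–C9 closure of an acyclic lactone dialdehyde (C8 aldehyde on C7, (E)-enal at C9) by CrCl2/Et3SiCl reductive cyclisation through a γ-silyloxyallylchromium species. This one operation is meant to set the ring, C8, C9, the (Z)-C1=C10 olefin and the O8/O9 differentiation.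
3. Enabling feature: the O8–C8–C9(O9)–C10(Me)=C1 unit, an anti-1,2-diol whose C9 carbinol is allylic to the trisubstituted olefin (retron of a γ-oxygenated allylmetal adding to a C8 aldehyde), held for closure by the cis-fused γ-lactone ring (O–C12–C11–C7–C6).
4. Lactone dialdehyde ⇐ cis-γ-lactone from a magnesium-catalysed anti-aldol of a succinate N-acylthiazolidinethione (C7, C8, C11, C12) with 8-silyloxygeranial (C1–C6, C9, C10 and both methyls; from geranyl acetate by allylic oxidation).
5. Ring order: γ-lactone first (step 7), ten-membered carbocycle second (step 10).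

Key step: step 10

Remark: the target is read as the (6S,7S,8S,9R)-1(10)Z,4E isomer with a cis-fused lactone (H-6, H-7, H-8 and H-9 on one face) and a (3R) side chain; (4R)-4-methyldihydrofuran-2(3H)-one is assumed to be purchasable in enantiopure form.

**Route**

Step 1
Reactants: 1 geranyl acetate
Product: 2 (2E,6E)-8-hydroxy-3,7-dimethylocta-2,6-dien-1-yl acetate
Conditions: SeO2 (0.3 equiv), t-BuOOH (3 equiv), salicylic acid (0.1 equiv), CH2Cl2, rt
Reagents that add atoms: tert-butyl hydroperoxide, CC(C)(C)OO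
Why: Riley allylic oxidation (ene reaction, then [2,3]-sigmatropic shift) hydroxylates the (E)-methyl group of the electron-richer terminal olefin and leaves the allylic acetate olefin alone.

Step 2
Reactants: 2 (2E,6E)-8-hydroxy-3,7-dimethylocta-2,6-dien-1-yl acetate
Product: 3 (2E,6E)-8-[(tert-butyldimethylsilyl)oxy]-3,7-dimethylocta-2,6-dien-1-yl acetate
Conditions: t-BuMe2SiCl, imidazole, DMF, 0 °C → rt
Reagents that add atoms: tert-butyldimethylsilyl chloride, CC(C)(C)[Si](C)(C)Cl
Why: Standard silyl ether formation on a primary allylic alcohol.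

Step 3
Reactants: 3 (2E,6E)-8-[(tert-butyldimethylsilyl)oxy]-3,7-dimethylocta-2,6-dien-1-yl acetate
Product: 4 (2E,6E)-8-[(tert-butyldimethylsilyl)oxy]-3,7-dimethylocta-2,6-dien-1-ol
Conditions: K2CO3 (0.2 equiv), MeOH, 0 °C → rt
Reagents that add atoms: none
Why: Base-catalysed transesterification removes the acetate without touching the silyl ether.

Step 4
Reactants: 4 (2E,6E)-8-[(tert-butyldimethylsilyl)oxy]-3,7-dimethylocta-2,6-dien-1-ol
Product: 5 (2E,6E)-8-[(tert-butyldimethylsilyl)oxy]-3,7-dimethylocta-2,6-dienal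
Conditions: MnO2 (excess), CH2Cl2, rt
Reagents that add atoms: none
Why: MnO2 oxidation of an allylic alcohol gives the enal under neutral conditions that preserve the (2E) geometry.

Step 5
Reactants: 6 (4S)-4-benzyl-1,3-thiazolidine-2-thione, 7 methyl 4-chloro-4-oxobutanoate
Product: 8 methyl 4-[(4S)-4-benzyl-2-thioxo-1,3-thiazolidin-3-yl]-4-oxobutanoate
Conditions: Et3N, DMAP (cat.), CH2Cl2, 0 °C → rt
Reagents that add atoms: none
Why: N-Acylation of the thiazolidinethione with the acid chloride gives the chiral imide that serves as aldol donor.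

Step 6
Reactants: 5 (2E,6E)-8-[(tert-butyldimethylsilyl)oxy]-3,7-dimethylocta-2,6-dienal, 8 methyl 4-[(4S)-4-benzyl-2-thioxo-1,3-thiazolidin-3-yl]-4-oxobutanoate
Product: 9 anti-aldol adduct as its trimethylsilyl ether (6S,7S in germacrane numbering)
Conditions: MgBr2·OEt2 (0.2 equiv), Et3N (2 equiv), Me3SiCl (1.5 equiv), EtOAc, rt
Reagents that add atoms: chlorotrimethylsilane, C[Si](C)(C)Cl
Why: Magnesium-halide-catalysed soft-enolisation anti-aldol reaction of an N-acylthiazolidinethione with an unsaturated aldehyde, in which the (Z)-enolate should react on the face away from the benzyl group in the non-chelated sense and silyl trapping makes the addition irreversible, setting C6 and C7 as (6S,7S) with the 6,7-anti relationship.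

Step 7
Reactants: 9 anti-aldol adduct as its trimethylsilyl ether
Product: 10 cis-γ-lactone imide with free C9 hydroxyl
Conditions: 48% aq. HF, MeCN, 0 °C → rt; then PPTS (cat.), toluene, 40 °C
Reagents that add atoms: none
Why: HF cleaves both silyl ethers and the freed C6 hydroxyl closes the γ-lactone on the methyl ester (acid-promoted lactonisation, 5-exo-trig) with retention at C6, so the anti-aldol relationship becomes the cis-4,5-disubstituted lactone.

Step 8
Reactants: 10 cis-γ-lactone imide with free C9 hydroxyl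
Product: 11 (4R,5S)-5-[(1E,5E)-7-hydroxy-2,6-dimethylhepta-1,5-dien-1-yl]-4-(hydroxymethyl)dihydrofuran-2(3H)-one
Conditions: NaBH4 (3 equiv), THF/H2O (4:1), 0 °C
Reagents that add atoms: none
Why: N-Acylthiazolidinethiones are activated amides that NaBH4 should reduce to the primary alcohol at 0 °C much faster than it attacks a γ-lactone, releasing the auxiliary.

Step 9
Reactants: 11 (4R,5S)-5-[(1E,5E)-7-hydroxy-2,6-dimethylhepta-1,5-dien-1-yl]-4-(hydroxymethyl)dihydrofuran-2(3H)-one
Product: 12 (2S,3S)-2-[(1E,5E)-2,6-dimethyl-7-oxohepta-1,5-dien-1-yl]-5-oxotetrahydrofuran-3-carbaldehyde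
Conditions: DMP (triacetoxy periodinane, 2.5 equiv), pyridine (5 equiv), CH2Cl2, 0 °C → rt; used crude at once
Reagents that add atoms: none
Why: Dess–Martin oxidation converts the primary and the allylic alcohol into the two aldehydes under buffered conditions that should not epimerise C7.

Step 10
Reactants: 12 (2S,3S)-2-[(1E,5E)-2,6-dimethyl-7-oxohepta-1,5-dien-1-yl]-5-oxotetrahydrofuran-3-carbaldehyde
Product: 15 8-hydroxy-9-(triethylsilyloxy)germacra-1(10)Z,4E-dien-12,6-olide, via γ-silyloxyallylchromium species 13 (not isolated), via chromium alkoxide 14 (not isolated)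
Conditions: CrCl2 (6 equiv), Et3SiCl (1.5 equiv), DMF/THF (1:3), 0 °C → rt, 12 added over 10 h by syringe pump (final 2 mM); pH 7 buffer work-up
Reagents that add atoms: chlorotriethylsilane, CC[Si](Cl)(CC)CC
Why: Proposed new method: divalent chromium activated by Et3SiCl should reduce only the conjugated aldehyde of 12 (two one-electron transfers, O-silylation) to the (E)-γ-silyloxyallylchromium species 13, in which C1–C10 is a single bond, so the (E)-geometry of the enal is erased; the closest known reaction types are the intermolecular CrCl2/R3SiCl cross-pinacol-type coupling of enals with aldehydes (anti-selective) and Nozaki–Hiyama–Kishi allylchromium macrocyclisations. The carbocycle closes by 10-exo-trig attack of C9 on the C8 aldehyde through a six-membered chair (Cr–O=C8···C9=C10–C1) that the cis-fused lactone (O–C12–C11–C7–C6) preorganises by holding both arms on one face. C9 is controlled by the (E)-enol silyl ether together with the equatorial position of C7 on the chair, which give the 8,9-anti diol pattern, and C8 by the C7 stereocentre, attack occurring anti to C11 with the tether-bearing C6 gauche as ring closure demands. The new C1=C10 bond should be (Z) because the tether can only span the chair with C2 axial on C1, that is, as an in-ring cis olefin. O8 and O9 leave the flask differentiated (C9–OSiEt3, C8–OH after hydrolysis of chromium alkoxide 14). The step needs chemoselective reduction of the enal (secured by its far easier reduction than that of the saturated C8 aldehyde) and C9- rather than C1-attack (secured because C1-attack would give an eight-membered ring containing the (E)-C4=C5 olefin), with high dilution suppressing oligomers.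

Step 11
Reactants: 15 8-hydroxy-9-(triethylsilyloxy)germacra-1(10)Z,4E-dien-12,6-olide
Product: 17 C11-(dimethylaminomethyl) lactone (Mannich base), via dilithium alkoxide enolate 16 (not isolated)
Conditions: LiN(i-Pr)2 (2.5 equiv), THF, −78 °C; then dimethyl(methylene)ammonium iodide (3 equiv), −78 → −20 °C
Reagents that add atoms: dimethyl(methylene)ammonium iodide, C=[N+](C)C.[I-]
Why: Mannich aminomethylation of the lactone lithium enolate, formed together with the C8 alkoxide so that the enolised lactone carbonyl is shielded from transesterification; the new C11 centre is irrelevant because step 12 removes it.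

Step 12
Reactants: 17 C11-(dimethylaminomethyl) lactone (Mannich base)
Product: 19 8-hydroxy-9-(triethylsilyloxy)germacra-1(10)Z,4E,11(13)-trien-12,6-olide, via trimethylammonium iodide 18 (not isolated)
Conditions: MeI (10 equiv), THF, rt; then sat. aq. NaHCO3, EtOAc, rt
Reagents that add atoms: none
Why: Exhaustive N-methylation followed by mild base-induced Hofmann-type β-elimination of trimethylamine is the classical entry to α-methylene-γ-butyrolactones.

Step 13
Reactants: 20 (4R)-4-methyldihydrofuran-2(3H)-one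
Product: 22 benzyl (3R)-4-hydroxy-3-methylbutanoate, via potassium hydroxy carboxylate 21 (not isolated)
Conditions: KOH (1.0 equiv), MeOH/H2O, rt; evaporate; BnBr (1.1 equiv), DMF, rt
Reagents that add atoms: potassium hydroxide, [K+].[OH-]; benzyl bromide, BrCc1ccccc1
Why: Saponification of the lactone and SN2 O-alkylation of the carboxylate give the hydroxy ester without touching the stereocentre, which is β to the carbonyl.

Step 14
Reactants: 22 benzyl (3R)-4-hydroxy-3-methylbutanoate, 23 octadecanoyl chloride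
Product: 24 (2R)-4-(benzyloxy)-2-methyl-4-oxobutyl octadecanoate
Conditions: pyridine (2 equiv), DMAP (0.05 equiv), CH2Cl2, 0 °C → rt
Reagents that add atoms: none
Why: DMAP-catalysed acylation of the primary alcohol with the acid chloride should be fast enough to outrun re-lactonisation.

Step 15
Reactants: 24 (2R)-4-(benzyloxy)-2-methyl-4-oxobutyl octadecanoate
Product: 25 (3R)-3-methyl-4-(octadecanoyloxy)butanoic acid
Conditions: H2 (1 atm), Pd/C (10% zerovalent palladium on carbon), EtOAc, rt
Reagents that add atoms: none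
Why: Hydrogenolysis cleaves the benzyl ester selectively while the alkyl ester is inert.

Step 16
Reactants: 19 8-hydroxy-9-(triethylsilyloxy)germacra-1(10)Z,4E,11(13)-trien-12,6-olide, 25 (3R)-3-methyl-4-(octadecanoyloxy)butanoic acid
Product: 27 8-O-acyl-9-O-triethylsilyl germacranolide, via O-acylisourea 26 (not isolated)
Conditions: DCC (1.5 equiv), DMAP (0.5 equiv), CH2Cl2, 0 °C → rt
Reagents that add atoms: none
Why: Steglich esterification of the only free hydroxyl (C8) with a β-branched acid that cannot epimerise.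

Step 17
Reactants: 27 8-O-acyl-9-O-triethylsilyl germacranolide
Product: 28 target, (6S,7S,8S,9R)-8-[(3R)-3-methyl-4-(octadecanoyloxy)butanoyloxy]-9-hydroxygermacra-1(10)Z,4E,11(13)-trien-12,6-olide
Conditions: HF·pyridine, pyridine, THF, 0 °C → rt
Reagents that add atoms: none
Why: Fluoride cleavage of the allylic triethylsilyl ether under buffered, mildly acidic conditions should leave the three esters and the α-methylene lactone intact and avoid 8→9 acyl migration.

**Compound list**

1 | geranyl acetate, (2E)-3,7-dimethylocta-2,6-dien-1-yl acetate | CC(=O)OC/C=C(\C)CCC=C(C)C | starting material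
2 | (2E,6E)-8-hydroxy-3,7-dimethylocta-2,6-dien-1-yl acetate | CC(=O)OC/C=C(\C)CC/C=C(\C)CO | intermediate
3 | (2E,6E)-8-[(tert-butyldimethylsilyl)oxy]-3,7-dimethylocta-2,6-dien-1-yl acetate | CC(=O)OC/C=C(\C)CC/C=C(\C)CO[Si](C)(C)C(C)(C)C | intermediate
4 | (2E,6E)-8-[(tert-butyldimethylsilyl)oxy]-3,7-dimethylocta-2,6-dien-1-ol | OC/C=C(\C)CC/C=C(\C)CO[Si](C)(C)C(C)(C)C | intermediate
5 | (2E,6E)-8-[(tert-butyldimethylsilyl)oxy]-3,7-dimethylocta-2,6-dienal | O=C/C=C(\C)CC/C=C(\C)CO[Si](C)(C)C(C)(C)C | intermediate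
6 | (4S)-4-benzyl-1,3-thiazolidine-2-thione | S=C1SC[C@H](Cc2ccccc2)N1 | starting material
7 | methyl 4-chloro-4-oxobutanoate | COC(=O)CCC(Cl)=O | starting material
8 | methyl 4-[(4S)-4-benzyl-2-thioxo-1,3-thiazolidin-3-yl]-4-oxobutanoate | COC(=O)CCC(=O)N1[C@@H](Cc2ccccc2)CSC1=S | intermediate
9 | methyl (3S,4S,5E,9E)-3-{[(4S)-4-benzyl-2-thioxo-1,3-thiazolidin-3-yl]carbonyl}-11-[(tert-butyldimethylsilyl)oxy]-6,10-dimethyl-4-[(trimethylsilyl)oxy]undeca-5,9-dienoate | COC(=O)C[C@H](C(=O)N1[C@@H](Cc2ccccc2)CSC1=S)[C@@H](O[Si](C)(C)C)/C=C(\C)CC/C=C(\C)CO[Si](C)(C)C(C)(C)C | intermediate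
10 | (4S)-4-benzyl-3-{[(2S,3S)-2-[(1E,5E)-7-hydroxy-2,6-dimethylhepta-1,5-dien-1-yl]-5-oxotetrahydrofuran-3-yl]carbonyl}-1,3-thiazolidine-2-thione | O=C(N1[C@@H](Cc2ccccc2)CSC1=S)[C@H]1CC(=O)O[C@H]1/C=C(\C)CC/C=C(\C)CO | intermediate
11 | (4R,5S)-5-[(1E,5E)-7-hydroxy-2,6-dimethylhepta-1,5-dien-1-yl]-4-(hydroxymethyl)dihydrofuran-2(3H)-one | OC[C@H]1CC(=O)O[C@H]1/C=C(\C)CC/C=C(\C)CO | intermediate
12 | (2S,3S)-2-[(1E,5E)-2,6-dimethyl-7-oxohepta-1,5-dien-1-yl]-5-oxotetrahydrofuran-3-carbaldehyde | O=C[C@H]1CC(=O)O[C@H]1/C=C(\C)CC/C=C(\C)C=O | intermediate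
13 | (E)-γ-(triethylsilyloxy)allyl chromium dichloride (trivalent chromium bound at C1, configuration at C1 labile), C8 aldehyde intact | O=C[C@H]1CC(=O)O[C@H]1/C=C(\C)CCC([Cr](Cl)Cl)/C(C)=C/O[Si](CC)(CC)CC | intermediate
14 | C8 chromium dichloride alkoxide of 15 | C1C(=O)O[C@H]2/C=C(\C)CC/C=C(/C)[C@@H](O[Si](CC)(CC)CC)[C@@H](O[Cr](Cl)Cl)[C@@H]12 | intermediate
15 | (3aR,4S,5R,6Z,10E,11aS)-4-hydroxy-6,10-dimethyl-5-[(triethylsilyl)oxy]-3a,4,5,8,9,11a-hexahydrocyclodeca[b]furan-2(3H)-one (ring stereocentres placed as in 28) | C1C(=O)O[C@H]2/C=C(\C)CC/C=C(/C)[C@@H](O[Si](CC)(CC)CC)[C@@H](O)[C@@H]12 | intermediate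
16 | dilithium C8 alkoxide / lactone enolate of 15 | C1=C(O[Li])O[C@H]2/C=C(\C)CC/C=C(/C)[C@@H](O[Si](CC)(CC)CC)[C@@H](O[Li])[C@@H]12 | intermediate
17 | 3-[(dimethylamino)methyl] derivative of 15 (C3 epimers, other centres as in 15) | CN(C)CC1C(=O)O[C@H]2/C=C(\C)CC/C=C(/C)[C@@H](O[Si](CC)(CC)CC)[C@@H](O)[C@@H]12 | intermediate
18 | N-methyl quaternary ammonium iodide of 17 | C[N+](C)(C)CC1C(=O)O[C@H]2/C=C(\C)CC/C=C(/C)[C@@H](O[Si](CC)(CC)CC)[C@@H](O)[C@@H]12.[I-] | intermediate
19 | (3aR,4S,5R,6Z,10E,11aS)-4-hydroxy-6,10-dimethyl-3-methylidene-5-[(triethylsilyl)oxy]-3a,4,5,8,9,11a-hexahydrocyclodeca[b]furan-2(3H)-one | C=C1C(=O)O[C@H]2/C=C(\C)CC/C=C(/C)[C@@H](O[Si](CC)(CC)CC)[C@@H](O)[C@@H]12 | intermediate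
20 | (4R)-4-methyldihydrofuran-2(3H)-one | C[C@H]1COC(=O)C1 | starting material
21 | potassium (3R)-4-hydroxy-3-methylbutanoate | [K+].[O-]C(=O)C[C@@H](C)CO | intermediate
22 | benzyl (3R)-4-hydroxy-3-methylbutanoate | O=C(C[C@@H](C)CO)OCc1ccccc1 | intermediate
23 | octadecanoyl chloride | CCCCCCCCCCCCCCCCCC(=O)Cl | starting material
24 | (2R)-4-(benzyloxy)-2-methyl-4-oxobutyl octadecanoate | O=C(C[C@@H](C)COC(=O)CCCCCCCCCCCCCCCCC)OCc1ccccc1 | intermediate
25 | (3R)-3-methyl-4-(octadecanoyloxy)butanoic acid | OC(=O)C[C@@H](C)COC(=O)CCCCCCCCCCCCCCCCC | intermediate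
26 | O-acylisourea from 25 and N,N'-dicyclohexylcarbodiimide | C1CCCCC1NC(=NC1CCCCC1)OC(=O)C[C@@H](C)COC(=O)CCCCCCCCCCCCCCCCC | intermediate
27 | (3aS,4S,5R,6Z,10E,11aS)-6,10-dimethyl-3-methylidene-2-oxo-5-[(triethylsilyl)oxy]-2,3,3a,4,5,8,9,11a-octahydrocyclodeca[b]furan-4-yl (3R)-3-methyl-4-(octadecanoyloxy)butanoate | C=C1C(=O)O[C@H]2/C=C(\C)CC/C=C(/C)[C@@H](O[Si](CC)(CC)CC)[C@@H](OC(=O)C[C@@H](C)COC(=O)CCCCCCCCCCCCCCCCC)[C@@H]12 | intermediate
28 | (3aS,4S,5R,6Z,10E,11aS)-5-hydroxy-6,10-dimethyl-3-methylidene-2-oxo-2,3,3a,4,5,8,9,11a-octahydrocyclodeca[b]furan-4-yl (3R)-3-methyl-4-(octadecanoyloxy)butanoate | C=C1C(=O)O[C@H]2/C=C(\C)CC/C=C(/C)[C@@H](O)[C@@H](OC(=O)C[C@@H](C)COC(=O)CCCCCCCCCCCCCCCCC)[C@@H]12 | target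

**Count and risks**

Total step count: 17. Longest linear sequence: 13 steps (steps 1–4, 6–12, 16, 17).

Steps most likely to fail:

1. Step 10 (proposed new method). The ring closure may lose to intermolecular coupling, or the closed transition state may fail to deliver the (Z)-olefin and the required facial selectivity at C8 and C9. Fallback with known chemistry, setting out from 12: a SmI2-mediated pinacol macrocyclisation (THF, high dilution) would close the same C8–C9 bond with retention of the enal geometry and give the (1(10)E)-8,9-diol lactone F1. MnO2 would oxidise only its allylic C9 hydroxyl to the (E)-hydroxy enone F2. n-Bu3P-catalysed addition–elimination should equilibrate the strained in-ring (E)-enone to the (Z)-hydroxy enone F3. Chelation-controlled reduction with Zn(BH4)2 should then give the 8,9-anti diol F4, whose less hindered allylic C9 hydroxyl would be silylated selectively (Et3SiCl, imidazole, −40 °C) to come back to the route at 15.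

2. Step 11. Under the strongly basic conditions the silyl group may migrate from O9 to the C8 alkoxide, and that alkoxide may attack the lactone (translactonisation). Fallback, setting out from 15: condensation with tert-butoxybis(dimethylamino)methane (neat, 80 °C), which needs no metal alkoxide or enolate, would give the enamino lactone F5; conjugate reduction with i-Bu2AlH (THF, −78 °C) and loss of dimethylamine on silica gel would come back to the route at 19, bypassing 17.

3. Step 9. The β-acyloxy aldehyde may epimerise at C7 or lose the lactone carboxylate by β-elimination during the double oxidation, and diol 11 may translactonise before it. Fallback, setting out from 10: thiolysis (EtSH, imidazole, CH2Cl2) would give the S-ethyl thioester F6; Fukuyama reduction (Et3SiH, Pd/C as zerovalent palladium on carbon, acetone) would give the hydroxy aldehyde F7 under neutral conditions; MnO2 would then oxidise only the allylic alcohol and come back to the route at 12, bypassing 11.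

**Further compounds**

F1 | step 10 | (1(10)E,4E)-8,9-dihydroxygermacra-1(10),4-dien-12,6-olide (C6, C7, C8 as in 15; C9 epimers) | C1C(=O)O[C@H]2/C=C(\C)CC/C=C(\C)C(O)[C@@H](O)[C@@H]12
F2 | step 10 | (1(10)E,4E)-8-hydroxy-9-oxogermacra-1(10),4-dien-12,6-olide (C6, C7, C8 as in 15) | C1C(=O)O[C@H]2/C=C(\C)CC/C=C(\C)C(=O)[C@@H](O)[C@@H]12
F3 | step 10 | (1(10)Z,4E)-8-hydroxy-9-oxogermacra-1(10),4-dien-12,6-olide (C6, C7, C8 as in 15) | C1C(=O)O[C@H]2/C=C(\C)CC/C=C(/C)C(=O)[C@@H](O)[C@@H]12
F4 | step 10 | (1(10)Z,4E)-8,9-dihydroxygermacra-1(10),4-dien-12,6-olide (all stereocentres as in 15) | C1C(=O)O[C@H]2/C=C(\C)CC/C=C(/C)[C@@H](O)[C@@H](O)[C@@H]12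
F5 | step 11 | 3-[(dimethylamino)methylidene] derivative of 15 (enamino lactone) | CN(C)C=C1C(=O)O[C@H]2/C=C(\C)CC/C=C(/C)[C@@H](O[Si](CC)(CC)CC)[C@@H](O)[C@@H]12
F6 | step 9 | S-ethyl (2S,3S)-2-[(1E,5E)-7-hydroxy-2,6-dimethylhepta-1,5-dien-1-yl]-5-oxotetrahydrofuran-3-carbothioate | CCSC(=O)[C@H]1CC(=O)O[C@H]1/C=C(\C)CC/C=C(\C)CO
F7 | step 9 | (2S,3S)-2-[(1E,5E)-7-hydroxy-2,6-dimethylhepta-1,5-dien-1-yl]-5-oxotetrahydrofuran-3-carbaldehyde | O=C[C@H]1CC(=O)O[C@H]1/C=C(\C)CC/C=C(\C)CO
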